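## Retrosynthetic overview

- Target 17 (7S carbinol; 3R,4S ring with the two arms cis) comes from bis-silyl ether 16 by desilylation. The ArCH2 bond of 16 is cut to aryl bromide 4 and the alkylborane from face-selective hydroboration of exocyclic alkene 14 (B-alkyl Suzuki–Miyaura coupling, sets the third stereocentre).
- 14 is cut at the carbinol–ring bond to aldehyde 7 and cyclic allyl acetate 13: an iridium-catalysed anti- and enantioselective carbonyl allylation with allylic transposition sets both remaining stereocentres (new step).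
- 4 and 7 both come from catechol (methylation, para-bromination, silylation; formylation of 4 gives 7).
- 13 comes from methyl 2-(bromomethyl)acrylate and allyl alcohol. The only ring that is built, the dihydrofuran, is closed first by ring-closing metathesis and becomes the tetrahydrofuran of the target; both arenes are bought as catechol.

Assumption: the ligand antipodes written ((S)-SEGPHOS, (S)-TRIP) are assigned by analogy with the parent reactions; the configuration of 14 is checked (Mosher esters) and the antipodal ligand is used if the sense is opposite.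

## Route

Step 1
Reactants: 1 catechol
Product: 2 guaiacol (2-methoxyphenol)
Conditions: MeI (1.0 equiv), K2CO3 (1.0 equiv), acetone, 56 °C
Reagents that add atoms: iodomethane, CI
Why: Williamson ether synthesis with one equivalent of MeI gives mainly the mono-ether, which is separated from veratrole and unreacted catechol by base extraction and distillation.

Step 2
Reactants: 2 guaiacol
Product: 3 4-bromo-2-methoxyphenol
Conditions: NBS (1.0 equiv), MeCN, 0 °C
Reagents that add atoms: N-bromosuccinimide, O=C1CCC(=O)N1Br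
Why: Electrophilic aromatic bromination is directed para to the free hydroxyl, the stronger donor.

Step 3
Reactants: 3 4-bromo-2-methoxyphenol
Product: 4 (4-bromo-2-methoxyphenoxy)triisopropylsilane
Conditions: TIPSCl (1.1 equiv), imidazole (2 equiv), DMF, rt
Reagents that add atoms: chlorotriisopropylsilane, CC(C)[Si](Cl)(C(C)C)C(C)C
Why: Imidazole-promoted O-silylation; the bulky aryl TIPS ether tolerates n-BuLi, warm carbonate and aqueous phosphate in the later steps.

Step 4
Reactants: 4 (4-bromo-2-methoxyphenoxy)triisopropylsilane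
Product: 7 3-methoxy-4-[(triisopropylsilyl)oxy]benzaldehyde, via aryllithium 5 (not isolated), via lithium hemiaminal alkoxide 6 (not isolated)
Conditions: n-BuLi (1.1 equiv), THF, −78 °C; DMF (2 equiv), −78 → 0 °C; H2O
Reagents that add atoms: N,N-dimethylformamide, CN(C)C=O
Why: Bromine–lithium exchange followed by Bouveault formylation; the tetrahedral adduct collapses to the aldehyde on aqueous quench.

Step 5
Reactants: 8 methyl 2-(bromomethyl)acrylate, 9 allyl alcohol (3 equiv)
Product: 10 methyl 2-[(allyloxy)methyl]acrylate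
Conditions: Et3N (1.5 equiv), CH2Cl2, 0 °C → rt
Reagents that add atoms: none
Why: Amine-mediated allylic substitution (Williamson-type etherification); SN2 and SN2′ attack on this symmetric allyl system give the same ether.

Step 6
Reactants: 10 methyl 2-[(allyloxy)methyl]acrylate
Product: 11 methyl 2,5-dihydrofuran-3-carboxylate
Conditions: second-generation Grubbs catalyst RuCl2(=CHPh)(H2IMes)(PCy3) (2 mol %), CH2Cl2, 40 °C
Reagents that add atoms: none
Why: Ring-closing olefin metathesis to a five-membered ring, driven by loss of ethene.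

Step 7
Reactants: 11 methyl 2,5-dihydrofuran-3-carboxylate
Product: 12 (2,5-dihydrofuran-3-yl)methanol
Conditions: i-Bu2AlH (2.3 equiv), CH2Cl2, −78 → 0 °C; Na2SO4·10H2O
Reagents that add atoms: none
Why: Clean 1,2-reduction of the conjugated ester to the allylic alcohol by the aluminium hydride.

Step 8
Reactants: 12 (2,5-dihydrofuran-3-yl)methanol
Product: 13 (2,5-dihydrofuran-3-yl)methyl acetate
Conditions: Ac2O (1.5 equiv), pyridine, DMAP (5 mol %), CH2Cl2, 0 °C → rt
Reagents that add atoms: acetic anhydride, CC(=O)OC(C)=O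
Why: DMAP-catalysed acylation of the primary allylic alcohol gives the ionisable allyl donor.

Step 9
Reactants: 7 3-methoxy-4-[(triisopropylsilyl)oxy]benzaldehyde, 13 (2,5-dihydrofuran-3-yl)methyl acetate (2 equiv)
Product: 14 (S)-[3-methoxy-4-(triisopropylsilyloxy)phenyl][(3R)-4-methylenetetrahydrofuran-3-yl]methanol
Conditions: [Ir(cod)Cl]2 (2.5 mol %), (S)-SEGPHOS (5 mol %), 4-cyano-3-nitrobenzoic acid (10 mol %), Cs2CO3 (20 mol %), i-PrOH (2 equiv), THF, 90 °C
Reagents that add atoms: none
Why: Proposed new method: iridium-catalysed transfer-hydrogenative carbonyl allylation with a cyclic β,γ-disubstituted allyl acetate as donor, which has not been shown; the cyclometallated monovalent iridium C,O-benzoate ionises 13 to a π-allyl complex of trivalent iridium, whose σ-form bound at the exocyclic CH2 adds to 7 through a closed chair transition state at the ring γ-carbon with allylic transposition, so that the ring-locked E geometry gives the anti pair and the chiral bisphosphine the 7S sense, while i-PrOH returns the metal to the monovalent state; the closest known reaction type is the Krische anti-crotylation of aldehydes with α-methylallyl acetate.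

Step 10
Reactants: 14 (S)-[3-methoxy-4-(triisopropylsilyloxy)phenyl][(3R)-4-methylenetetrahydrofuran-3-yl]methanol, 4 (4-bromo-2-methoxyphenoxy)triisopropylsilane (1.3 equiv)
Product: 16 (S)-[3-methoxy-4-(triisopropylsilyloxy)phenyl]{(3R,4S)-4-[3-methoxy-4-(triisopropylsilyloxy)benzyl]tetrahydrofuran-3-yl}methanol, via alkyl-9-BBN borane 15 (not isolated)
Conditions: 9-BBN dimer (2.2 equiv B–H), THF, 0 °C → rt; then 4, Pd(OAc)2 (5 mol %), SPhos (10 mol %), aq K3PO4 (3 equiv), THF, 60 °C
Reagents that add atoms: none
Why: Anti-Markovnikov hydroboration delivers hydrogen to the ring carbon from the face opposite the neighbouring CH(OH)Ar arm, so the new CH2–B arm is cis to it, and the B-alkyl Suzuki–Miyaura coupling (zerovalent palladium, oxidative addition into 4, base-assisted transmetalation, reductive elimination) forms the Ar–CH2 bond without touching that stereocentre; the excess borane covers slow reaction with the free hydroxyl.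

Step 11
Reactants: 16 (S)-[3-methoxy-4-(triisopropylsilyloxy)phenyl]{(3R,4S)-4-[3-methoxy-4-(triisopropylsilyloxy)benzyl]tetrahydrofuran-3-yl}methanol
Product: 17 (S)-(4-hydroxy-3-methoxyphenyl)[(3R,4S)-4-(4-hydroxy-3-methoxybenzyl)tetrahydrofuran-3-yl]methanol (target)
Conditions: n-Bu4NF (2.5 equiv), AcOH (2.5 equiv), THF, 0 °C
Reagents that add atoms: none
Why: Fluoride-mediated desilylation of both aryl silyl ethers; acetic acid buffering keeps the p-hydroxybenzylic alcohol from forming a quinone methide.

## Compound list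

1 | catechol (benzene-1,2-diol) | Oc1ccccc1O | starting material
2 | guaiacol (2-methoxyphenol) | COc1ccccc1O | intermediate
3 | 4-bromo-2-methoxyphenol | COc1cc(Br)ccc1O | intermediate
4 | (4-bromo-2-methoxyphenoxy)triisopropylsilane | COc1cc(Br)ccc1O[Si](C(C)C)(C(C)C)C(C)C | intermediate
5 | [3-methoxy-4-(triisopropylsilyloxy)phenyl]lithium | COc1cc([Li])ccc1O[Si](C(C)C)(C(C)C)C(C)C | intermediate
6 | lithium (dimethylamino)[3-methoxy-4-(triisopropylsilyloxy)phenyl]methanolate (racemic) | COc1cc(C(O[Li])N(C)C)ccc1O[Si](C(C)C)(C(C)C)C(C)C | intermediate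
7 | 3-methoxy-4-[(triisopropylsilyl)oxy]benzaldehyde | COc1cc(C=O)ccc1O[Si](C(C)C)(C(C)C)C(C)C | intermediate
8 | methyl 2-(bromomethyl)acrylate | C=C(CBr)C(=O)OC | starting material
9 | allyl alcohol (prop-2-en-1-ol) | C=CCO | starting material
10 | methyl 2-[(allyloxy)methyl]acrylate | C=CCOCC(=C)C(=O)OC | intermediate
11 | methyl 2,5-dihydrofuran-3-carboxylate | COC(=O)C1=CCOC1 | intermediate
12 | (2,5-dihydrofuran-3-yl)methanol | OCC1=CCOC1 | intermediate
13 | (2,5-dihydrofuran-3-yl)methyl acetate | CC(=O)OCC1=CCOC1 | intermediate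
14 | (S)-[3-methoxy-4-(triisopropylsilyloxy)phenyl][(3R)-4-methylenetetrahydrofuran-3-yl]methanol | C=C1COC[C@@H]1[C@H](O)c1ccc(O[Si](C(C)C)(C(C)C)C(C)C)c(OC)c1 | intermediate
15 | 9-({(3S,4R)-4-[(S)-hydroxy(3-methoxy-4-(triisopropylsilyloxy)phenyl)methyl]tetrahydrofuran-3-yl}methyl)-9-borabicyclo[3.3.1]nonane | B1(C[C@@H]2COC[C@@H]2[C@H](O)c2ccc(O[Si](C(C)C)(C(C)C)C(C)C)c(OC)c2)C2CCCC1CCC2 | intermediate
16 | (S)-[3-methoxy-4-(triisopropylsilyloxy)phenyl]{(3R,4S)-4-[3-methoxy-4-(triisopropylsilyloxy)benzyl]tetrahydrofuran-3-yl}methanol | COc1cc(C[C@@H]2COC[C@@H]2[C@H](O)c2ccc(O[Si](C(C)C)(C(C)C)C(C)C)c(OC)c2)ccc1O[Si](C(C)C)(C(C)C)C(C)C | intermediate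
17 | (S)-(4-hydroxy-3-methoxyphenyl)[(3R,4S)-4-(4-hydroxy-3-methoxybenzyl)tetrahydrofuran-3-yl]methanol | COc1cc(C[C@@H]2COC[C@@H]2[C@H](O)c2ccc(O)c(OC)c2)ccc1O | target

## Step count and risks

Total steps: 11. Longest linear sequence: 7 (steps 1, 2, 3, 4, 9, 10, 11; the branch 5, 6, 7, 8, 9, 10, 11 is equally long).

**Step 9 (the proposed new allylation).** Ionisation of the trisubstituted cyclic allyl acetate may be slow, the π-allyl may lose a β-hydrogen and aromatise to 3-methylfuran, and the aryl silyl ether may suffer under warm carbonate. The fallback uses known chemistry and sets out from 13. Palladium-catalysed Miyaura borylation (Pd2(dba)3, B2pin2, DMSO, 50 °C) gives the allylboronate 2-[(2,5-dihydrofuran-3-yl)methyl]-4,4,5,5-tetramethyl-1,3,2-dioxaborolane F1. Chiral phosphoric acid catalysed allylboration of 7 with F1 ((S)-TRIP 5 mol %, 4 Å sieves, toluene, −30 °C) goes through the same chair transition state with the ring-locked E geometry and gives the pinacol borate ester of the anti alcohol F2. Aqueous work-up hydrolyses F2, and the route is rejoined at 14.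

**Step 10 (facial selectivity of the hydroboration and coupling of a β-branched alkylborane in the presence of a free hydroxyl).** The fallback sets out from 14 and separates the stereo-defining event from the C–C coupling:
- Silylation (TBSOTf, 2,6-lutidine, CH2Cl2, −78 °C) gives the tert-butyldimethylsilyl ether of 14 F3, whose larger arm shields its face more strongly.
- 9-BBN gives the alkylborane F4, and NaOH/H2O2 oxidises it to the cis primary alcohol F5; any trans isomer is removed on silica at this stage.
- CBr4/PPh3 gives the cis bromide F6.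
- Nickel-catalysed reductive cross-electrophile coupling with 4 (NiBr2(dme) 10 mol %, 4,4′-di-tert-butyl-2,2′-bipyridine, Zn dust, NaI, DMA, 60 °C) gives the tris-silyl ether of the target F7.
- n-Bu4NF/AcOH removes all three silyl groups, and the fallback comes back at 17.

**Step 1 (mono- versus di-methylation of catechol).** If the statistical mixture is unworkable, the fallback sets out from 1. Exhaustive methylation (MeI 2.5 equiv, K2CO3, acetone, 56 °C) gives veratrole (1,2-dimethoxybenzene) F8. Nucleophilic mono-demethylation with NaSEt (DMF, 150 °C) stops at the phenoxide and comes back at 2.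

Further compounds

F1 | step 9 | 2-[(2,5-dihydrofuran-3-yl)methyl]-4,4,5,5-tetramethyl-1,3,2-dioxaborolane | CC1(C)OB(CC2=CCOC2)OC1(C)C
F2 | step 9 | pinacol borate ester of 14: 2-{(S)-[3-methoxy-4-(triisopropylsilyloxy)phenyl][(3R)-4-methylenetetrahydrofuran-3-yl]methoxy}-4,4,5,5-tetramethyl-1,3,2-dioxaborolane | C=C1COC[C@@H]1[C@H](OB1OC(C)(C)C(C)(C)O1)c1ccc(O[Si](C(C)C)(C(C)C)C(C)C)c(OC)c1
F3 | step 10 | tert-butyl{(S)-[3-methoxy-4-(triisopropylsilyloxy)phenyl][(3R)-4-methylenetetrahydrofuran-3-yl]methoxy}dimethylsilane | C=C1COC[C@@H]1[C@H](O[Si](C)(C)C(C)(C)C)c1ccc(O[Si](C(C)C)(C(C)C)C(C)C)c(OC)c1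
F4 | step 10 | 9-({(3S,4R)-4-[(S)-(tert-butyldimethylsilyloxy)(3-methoxy-4-(triisopropylsilyloxy)phenyl)methyl]tetrahydrofuran-3-yl}methyl)-9-borabicyclo[3.3.1]nonane | B1(C[C@@H]2COC[C@@H]2[C@H](O[Si](C)(C)C(C)(C)C)c2ccc(O[Si](C(C)C)(C(C)C)C(C)C)c(OC)c2)C2CCCC1CCC2
F5 | step 10 | [(3R,4R)-4-{(S)-[(tert-butyldimethylsilyl)oxy][3-methoxy-4-(triisopropylsilyloxy)phenyl]methyl}tetrahydrofuran-3-yl]methanol | OC[C@@H]1COC[C@@H]1[C@H](O[Si](C)(C)C(C)(C)C)c1ccc(O[Si](C(C)C)(C(C)C)C(C)C)c(OC)c1
F6 | step 10 | tert-butyl{(S)-[(3R,4S)-4-(bromomethyl)tetrahydrofuran-3-yl][3-methoxy-4-(triisopropylsilyloxy)phenyl]methoxy}dimethylsilane | BrC[C@@H]1COC[C@@H]1[C@H](O[Si](C)(C)C(C)(C)C)c1ccc(O[Si](C(C)C)(C(C)C)C(C)C)c(OC)c1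
F7 | step 10 | tert-butyl[(S)-[3-methoxy-4-(triisopropylsilyloxy)phenyl]{(3R,4S)-4-[3-methoxy-4-(triisopropylsilyloxy)benzyl]tetrahydrofuran-3-yl}methoxy]dimethylsilane | COc1cc(C[C@@H]2COC[C@@H]2[C@H](O[Si](C)(C)C(C)(C)C)c2ccc(O[Si](C(C)C)(C(C)C)C(C)C)c(OC)c2)ccc1O[Si](C(C)C)(C(C)C)C(C)C
F8 | step 1 | veratrole (1,2-dimethoxybenzene) | COc1ccccc1OC
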